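(All runs come from a simulation from invented constants, and the scatter is random.)

- I began with the easy step: a first-order decay falls by a factor of e in each time constant, and in Saturday's run the starting material was read at 51.1% after 50.0 min, which gave a time constant of 74.5 min.

| flask | starting material | protic impurity | temperature | remark | time |
|---|---|---|---|---|---|
| Saturday's | 2.6 M | 0.39 M | 110 °C | run made earlier |  |
| dusk | 2.6 M | 0.780 M | 110 °C |  | 4.0 h |
| spring | 2.6 M | 0.780 M | 120 °C |  | 4.0 h |
| noon | 2.6 M | 0.780 M | 130 °C |  | 4.0 h |

- Saturday's (time / min: target / %, starting material / %): 6.00: 3.4, 91.6; 15.0: 7.5, 80.4; 30.0: 13.3, 66.3; 50.0: 19.6, 51.1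

(scatter of a reading: 0.5 percentage points)

- the earlier runs do not show what temperature does; that part of a forecast is a guess
- no earlier run changes the charge of protic impurity; that part of a forecast is a guess

* which of the two there is more of at the end, dusk (side product A / target)
* which of the two there is more of at the end, spring (side product A / target)
* which of the two there is more of at the end, noon (side product A / target)
* final target, as a percentage of the starting material charged, in dusk
* final target, as a percentage of the starting material charged, in spring
* final target, as a percentage of the starting material charged, in noon

- I counted turnovers, and 3.22 came out for dusk, a turnover count being the time allowed divided by the time constant (the Damköhler number of the field).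
- Dusk looks nearly the same as Saturday's run, with equal c(starting material) and equal temperature, but Saturday's last reading held 0.671 turnovers. Saturday's run stood at 51.1% left because its count was lower than dusk's, while my count left 3.98% in dusk.
- Target was read at 40.1% of the starting material consumed, so I reckoned 38.5% target in dusk.
- But c(protic impurity) in dusk was twice Saturday's, and what that does was a guess, as was the effect of the heat in spring and noon.
- Saturday's run read no side product A, so I did not book the unread rest there: a product further down a chain needs turnovers of its own. I leaned to target ahead in dusk.
- The forecast named side product A, side product A and side product A for dusk, spring and noon, with target at 28%, 27% and 25%, holding that “The other 60% goes to side product A”.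
- At the end dusk held 34.9% target and 8.40% side product A, spring 36.2% target and 28.7% side product A, and noon 35.7% target and 41.7% side product A, so target led in dusk, target led in spring and side product A led in noon, and dusk kept 4.14% starting material.

    starting material ⇌ intermediate A (K = 20.0, k = 0.00600 min⁻¹, Ea = 128 kJ mol⁻¹, ΔH = 14.0 kJ mol⁻¹)
    intermediate A → intermediate B (k = 0.00380 min⁻¹, Ea = 116 kJ mol⁻¹)
    starting material → target (k = 0.00530 min⁻¹, Ea = 115 kJ mol⁻¹)
    intermediate B → side product A (k = 0.00710 min⁻¹, Ea = 117 kJ mol⁻¹)
    intermediate B ⇌ intermediate C (K = 0.600, k = 0.00140 min⁻¹, Ea = 123 kJ mol⁻¹, ΔH = −52.0 kJ mol⁻¹)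
    intermediate C → side product B (k = 0.00370 min⁻¹, Ea = 123 kJ mol⁻¹)
    starting material + protic impurity → quenched substrate (k = 0.00840 L mol⁻¹ min⁻¹, Ea = 87.0 kJ mol⁻¹)
    (constants at 110 °C)

- In dusk the step from intermediate A to intermediate B had a time constant of 4.39 h, so 4.0 h held 0.912 turnovers of it, fewer than my 3.22 for starting material, and dusk stood at 19.8% intermediate A and 8.40% side product A. In noon that step's half-life was 0.50 h, a time constant of 0.720 h, and 4.0 h held 5.55 turnovers, with 0.219% intermediate A and 41.7% side product A, while the noon flask stopped at 1.5 h, at 2.08 turnovers, held 7.56% intermediate A and 29.2% side product A.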